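**Plan**
1. Cuts: last, the two amide N–C(O) bonds to the dibromopyrrole units. Before that, the single C–C bond between the methine carbon (C*) and C-5 of the trisubstituted 2-aminoimidazole (ring B).
2. Enabling feature: without its acyl groups the target is an exact head-to-tail dimer (2 × C6H10N4) of one 2-amino-4-(3-aminopropenyl)imidazole. This unit is ambiphilic: ring C-5–H is an ene-guanidine nucleophile, and the exocyclic carbon next to C-4 is a cation site (4-alkylidene-imidazolium). C* on ring A and C-5 of ring B are therefore natural partners.
3. Forward: both imidazole rings are bought as 2-aminoimidazole and no ring is built. Hydroxyalkylation with 3-phthalimidopropanal gives one racemic carbinol; its acetate 6 is the cation precursor and its elimination product 8 is the nucleophile.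
4. Chain union (step 4): rac-6 ionises to a planar azafulvenium ion paired with a chiral phosphate, and C-5 of 8 attacks C*. One chain is left saturated and the other E-olefinic, as in the target.
5. Stereochemistry: the only stereocentre comes from this enantioconvergent step (both enantiomers of 6 → one cation → one open face) under counter-anion control. No later step touches it.
6. End game: one hydrazinolysis frees all four nitrogens, and one double acylation installs both 4,5-dibromopyrrole-2-carboxamides.

Key step: step 4

Assumption: the sense of induction of the phosphate cannot be read from a close analogue. Whichever enantiomer of the acid is found to deliver (S)-10 is taken.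

**Step 1**
Reactants: 1 2-aminoimidazole hemisulfate; 2 3-phthalimidopropanal
Product: 4 rac-2-[3-(2-amino-1H-imidazol-4-yl)-3-hydroxypropyl]isoindoline-1,3-dione, via 2-aminoimidazole free base 3 (not isolated)
Conditions: Na2CO3, H2O–MeOH, rt; then 2 (0.5 equiv per 3), MeOH–THF, rt to 40 °C
Reagents that add atoms: none
Why: The free base is an ene-guanidine whose C-4(5) adds to aliphatic aldehydes under neutral conditions (hydroxyalkylation of 2-aminoimidazoles, an aldol-type SEAr), N-adducts being reversible and the excess of 3 holding the reaction at the mono-adduct, and the carbinol centre is left racemic on purpose because steps 3 and 4 erase it.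

**Step 2**
Reactants: 4 rac-carbinol
Product: 6 rac-1-(2-acetamido-1H-imidazol-4-yl)-3-phthalimidopropyl acetate, via rac-1-(2-acetamido-1-acetylimidazol-4-yl)-3-phthalimidopropyl acetate 5 (not isolated)
Conditions: Ac2O (5 equiv), pyridine, 0 °C to rt; then H2O–THF, rt
Reagents that add atoms: acetic anhydride, CC(=O)OC(C)=O
Why: Exhaustive acetylation followed by selective hydrolysis of the azolide-type ring N-acetyl group leaves the exocyclic amide and the ester, and since the nitrogens are acylated before the secondary alcohol, the ring is already a weaker donor when the acetate forms, so 6 should be isolable.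

**Step 3**
Reactants: 6 rac-acetate (the part set aside for the nucleophile)
Product: 8 N-{4-[(E)-3-phthalimidoprop-1-en-1-yl]-1H-imidazol-2-yl}acetamide, via N-[4-(3-phthalimidopropylidene)-4H-imidazol-2-yl]acetamide 7 (not isolated)
Conditions: DBU (1.2 equiv), MeCN, rt to 50 °C
Reagents that add atoms: none
Why: This is a vinylogous E1cB elimination of the kind used to turn imidazolyl carbinol derivatives into 4-vinylimidazoles, in which loss of the ring N–H expels acetate to give 7 and a base-mediated proton shift from the adjacent CH2 restores the aromatic ring and gives the conjugated, thermodynamically preferred E-alkene.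

**Step 4**
Reactants: 6 rac-acetate (1 equiv); 8 E-alkenylimidazole (2.5 equiv, excess recovered)
Product: 10 N-{5-[(1S)-1-(2-acetamido-1H-imidazol-4-yl)-3-phthalimidopropyl]-4-[(E)-3-phthalimidoprop-1-en-1-yl]-1H-imidazol-2-yl}acetamide, via 2-acetamido-4-(3-phthalimidopropylidene)-4H-imidazol-3-ium TRIP phosphate ion pair 9 (not isolated)
Conditions: TRIP (10 mol %, the one enantiomer that gives (S)-10), 4 Å MS, CH2Cl2, 0 °C to rt, 6 added in portions, stopped when 6 is consumed
Reagents that add atoms: none
Why: Proposed new method: the catalyst proton rests on ring N-3 of 6 (an on-path state) and the bound phosphate relays it to the acetate as this leaves, so both enantiomers of 6 collapse to the same planar 4-alkylidene-4H-imidazolium 9, which stays paired with the chiral phosphate and is attacked at its exocyclic carbon C* by C-5 of 8, after which the phosphate takes H-5, ring B rearomatises and the acid is returned. The closest known reaction types are the chiral-phosphoric-acid-catalysed enantioconvergent Friedel–Crafts substitution of racemic 3-indolyl and 2-pyrrolyl carbinols through alkylidene-azolium phosphate ion pairs and the achiral acid-promoted C-alkylation of 2-aminoimidazoles by (2-aminoimidazol-4-yl)carbinols, and what is new is an imidazole-derived cation under counter-anion control. No ring is closed; the step forms one C–C bond, joins the two C3N chains and creates the only stereocentre. That centre is controlled by the phosphate alone: one of its oxygens accepts the N–H next to the alkylidene carbon of 9 (which also turns the phthalimidoethyl arm towards C-5–H and fixes the alkylidene geometry), the other accepts the ring N–H next to C-5 of 8, and the 2,4,6-triisopropylphenyl walls leave one face of C* open. The step needs C-5 attack over N and alkene-terminus attack, and dimer over oligomer: N-alkylation is reversible under acid, the alkene terminus carries the hindering and inductively deactivating phthalimidomethyl group, and 8 outruns 6 and 10 as nucleophile because its σ-complex is an allyl-extended amidinium ion, its C-5 has a flat neighbour and it is in excess, while the alkene of 10 is twisted out of conjugation by its new neighbour. Side equilibria are harmless, since loss of a proton from 9 only gives more 8, reprotonation of 8 at the alkene terminus regenerates 9, and acetate ion pairs return to 6.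

**Step 5**
Reactants: 10 (S)-dimer
Product: 11 5-[(1S)-3-amino-1-(2-amino-1H-imidazol-4-yl)propyl]-4-[(E)-3-aminoprop-1-en-1-yl]-1H-imidazol-2-amine
Conditions: N2H4·H2O (excess), degassed EtOH, Ar, 75 °C
Reagents that add atoms: none
Why: Ing–Manske hydrazinolysis opens both phthalimides and the same reagent cleaves the two acylguanidine-type acetamides (hydrazinolysis of N-(imidazol-2-yl)acetamides), while the basic, non-ionising medium leaves the C–H stereocentre alone and exclusion of oxygen prevents diimide reduction of the E-alkene.

**Step 6**
Reactants: 11 tetraamine; 12 2,2,2-trichloro-1-(4,5-dibromo-1H-pyrrol-2-yl)ethanone (2.1 equiv)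
Product: 13 target, N-[(3S)-3-(2-amino-1H-imidazol-4-yl)-3-{2-amino-4-[(E)-3-(4,5-dibromo-1H-pyrrole-2-carboxamido)prop-1-en-1-yl]-1H-imidazol-5-yl}propyl]-4,5-dibromo-1H-pyrrole-2-carboxamide
Conditions: i-Pr2NEt, DMF, rt
Reagents that add atoms: none
Why: In this haloform-type acyl transfer from the trichloromethyl ketone the two primary alkylamines are far more nucleophilic than the guanidine-like 2-aminoimidazoles, so both amides should form chemoselectively, as is standard for pyrrole–imidazole alkaloids, and no bond at the stereocentre is touched.

**Compound list**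
1 | 2-aminoimidazole hemisulfate | Nc1ncc[nH]1.Nc1ncc[nH]1.OS(=O)(=O)O | starting material
2 | 3-phthalimidopropanal | O=CCCN1C(=O)c2ccccc2C1=O | starting material
3 | 2-aminoimidazole free base (not isolated) | Nc1ncc[nH]1 | intermediate
4 | rac-2-[3-(2-amino-1H-imidazol-4-yl)-3-hydroxypropyl]isoindoline-1,3-dione | Nc1nc(C(O)CCN2C(=O)c3ccccc3C2=O)c[nH]1 | intermediate
5 | rac-1-(2-acetamido-1-acetylimidazol-4-yl)-3-phthalimidopropyl acetate (not isolated) | CC(=O)Nc1nc(C(CCN2C(=O)c3ccccc3C2=O)OC(C)=O)cn1C(C)=O | intermediate
6 | rac-1-(2-acetamido-1H-imidazol-4-yl)-3-phthalimidopropyl acetate | CC(=O)Nc1nc(C(CCN2C(=O)c3ccccc3C2=O)OC(C)=O)c[nH]1 | intermediate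
7 | N-[4-(3-phthalimidopropylidene)-4H-imidazol-2-yl]acetamide (not isolated) | CC(=O)NC1=NC(=CCCN2C(=O)c3ccccc3C2=O)C=N1 | intermediate
8 | N-{4-[(E)-3-phthalimidoprop-1-en-1-yl]-1H-imidazol-2-yl}acetamide | CC(=O)Nc1nc(/C=C/CN2C(=O)c3ccccc3C2=O)c[nH]1 | intermediate
9 | 2-acetamido-4-(3-phthalimidopropylidene)-4H-imidazol-3-ium, counter-ion TRIP phosphate (cation drawn; not isolated) | CC(=O)NC1=[NH+]C(=CCCN2C(=O)c3ccccc3C2=O)C=N1 | intermediate
10 | (S)-bis-acetamide bis-phthalimide dimer | CC(=O)Nc1ncc([C@H](CCN2C(=O)c3ccccc3C2=O)c2[nH]c(NC(C)=O)nc2/C=C/CN2C(=O)c3ccccc3C2=O)[nH]1 | intermediate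
11 | (S)-tetraamine | Nc1ncc([C@H](CCN)c2[nH]c(N)nc2/C=C/CN)[nH]1 | intermediate
12 | 2,2,2-trichloro-1-(4,5-dibromo-1H-pyrrol-2-yl)ethanone | O=C(c1cc(Br)c(Br)[nH]1)C(Cl)(Cl)Cl | starting material
13 | target (CID11411715), (S) | Nc1ncc([C@H](CCNC(=O)c2cc(Br)c(Br)[nH]2)c2[nH]c(N)nc2/C=C/CNC(=O)c2cc(Br)c(Br)[nH]2)[nH]1 | target

Total step count: 6. Longest linear sequence: 6 (steps 1–6, because 8 is drawn from 6).

**Steps most likely to fail**

1. **Step 4.** The basic imidazoles level the acid, so the ion pair may be loose and the facial selectivity poor. The product may also be alkylated further.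
 - The fallback gives up asymmetric induction and sets out from 6 and 8.
 - The same union is run with an achiral acid (diphenyl phosphate or CF3CO2H, CH2Cl2, rt). This is the known acid-promoted C-alkylation of aminoimidazoles by aminoimidazolyl carbinol derivatives, and it gives the racemic dimer F1.
 - Preparative SFC on a polysaccharide-based chiral stationary phase separates this into 10 and the (R)-dimer F2.
 - The route is rejoined at 10.

2. **Step 1.** The basic aminoimidazole may cause β-elimination of phthalimide from the aldehyde, and a second hydroxyalkylation may occur at the free ring carbon.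
 - The fallback replaces the hydroxyalkylation by cross-coupling and sets out from 1.
 - Liberation with Na2CO3 and acetylation with Ac2O give N-(1H-imidazol-2-yl)acetamide F3.
 - NIS (1 equiv, MeCN) gives N-(4-iodo-1H-imidazol-2-yl)acetamide F4.
 - Mizoroki–Heck coupling with commercial N-allylphthalimide (Pd(OAc)2, P(o-tol)3, NaOAc, DMF, 90 °C) gives 8.
 - Mukaiyama hydration of part of 8 (Mn(dpm)3 cat., PhSiH3, O2, i-PrOH) places the hydroxyl on the imidazolyl-stabilised radical carbon and gives rac-N-[4-(1-hydroxy-3-phthalimidopropyl)-1H-imidazol-2-yl]acetamide F5.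
 - Acetylation under the conditions of step 2 leads through 5 to 6.
 - The route is rejoined at 8 and 6.

3. **Step 5.** The two acetamides may cleave incompletely at temperatures that the alkene and the stereocentre tolerate, adventitious diimide may reduce the alkene, and the very polar tetraamine may be lost on isolation.
 - The fallback avoids hydrazine, keeps the acetamides to the end and sets out from 10.
 - Reductive phthalimide cleavage (NaBH4, i-PrOH–H2O, rt; then AcOH, 80 °C) gives the (S)-diamine bis-acetamide F6.
 - Acylation with 12 (i-Pr2NEt, DMF, rt) gives the (S)-N2,N2′-diacetyl derivative of the target F7.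
 - Acid methanolysis (HCl, MeOH, 50 °C) removes the two activated acetamides and spares the pyrrole carboxamides.
 - The route is rejoined at 13.

**Further compounds**
F1 | step 4 | racemic bis-acetamide bis-phthalimide dimer | CC(=O)Nc1ncc(C(CCN2C(=O)c3ccccc3C2=O)c2[nH]c(NC(C)=O)nc2/C=C/CN2C(=O)c3ccccc3C2=O)[nH]1
F2 | step 4 | (R)-bis-acetamide bis-phthalimide dimer | CC(=O)Nc1ncc([C@@H](CCN2C(=O)c3ccccc3C2=O)c2[nH]c(NC(C)=O)nc2/C=C/CN2C(=O)c3ccccc3C2=O)[nH]1
F3 | step 1 | N-(1H-imidazol-2-yl)acetamide | CC(=O)Nc1ncc[nH]1
F4 | step 1 | N-(4-iodo-1H-imidazol-2-yl)acetamide | CC(=O)Nc1nc(I)c[nH]1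
F5 | step 1 | rac-N-[4-(1-hydroxy-3-phthalimidopropyl)-1H-imidazol-2-yl]acetamide | CC(=O)Nc1nc(C(O)CCN2C(=O)c3ccccc3C2=O)c[nH]1
F6 | step 5 | (S)-diamine bis-acetamide | CC(=O)Nc1ncc([C@H](CCN)c2[nH]c(NC(C)=O)nc2/C=C/CN)[nH]1
F7 | step 5 | (S)-N2,N2′-diacetyl derivative of the target | CC(=O)Nc1ncc([C@H](CCNC(=O)c2cc(Br)c(Br)[nH]2)c2[nH]c(NC(C)=O)nc2/C=C/CNC(=O)c2cc(Br)c(Br)[nH]2)[nH]1
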